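I had to choose the initiator loading for the next run: 5 mol% as in flask epsilon, or 15 mol% as in flask theta. The choice hung on how much of the charge the radicals could carry in 4.0 d.

all flasks: starting material 2.0 M; transfer agent 2.00 M; gas 130 mM (held); time 4.0 d
- epsilon: initiator 5 mol%
- theta: initiator 15 mol%

- which of these there is most of at the end, counted by the starting material in it, epsilon (side product / target / starting material / first chain carrier)
- which of these there is most of at the end, counted by the starting material in it, theta (side product / target / starting material / first chain carrier)
- final amount of the leader among these, as a percentage of the starting material charged, in epsilon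
- final amount of the leader among these, as a percentage of the starting material charged, in theta

- percent here means starting material units held: one ended chains A counts as two
- two of one species on the left: rate k times its square, two consumed each time
- at the start none of partner is dissolved
- run time (epsilon): 4.0 d

    initiator → 2 initiating radical (k1 = 0.020 h⁻¹)
    starting material + initiating radical → capped initiator + first chain carrier (k2 = 1.4 × 10⁷ M⁻¹ h⁻¹)
    partner + first chain carrier → target + second chain carrier (k3 = 4.1 × 10⁶ M⁻¹ h⁻¹)
    starting material + second chain carrier → by-product + first chain carrier (k4 = 5.6 × 10⁵ M⁻¹ h⁻¹)
    transfer agent + first chain carrier → side product + idle radical (k5 = 61000 M⁻¹ h⁻¹)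
    2 idle radical → ended radicals (k6 = 4 × 10⁷ M⁻¹ s⁻¹)
    2 first chain carrier → ended chains A (k7 = 8 × 10⁷ M⁻¹ s⁻¹)
    2 second chain carrier → ended chains B (k8 = 2.3 × 10⁷ M⁻¹ s⁻¹)
    starting material ⇌ dormant form (K9 = 0.43, k9 = 0.012 h⁻¹)
    gas ⇌ partner, rate k10*(csat - [partner]) (k10 = 0.38 h⁻¹, csat = 130 mM)
    partner → decomposed reagent (k11 = 0.012 h⁻¹)

Each initiating radical puts one unit of starting material into the first chain carrier, and that carrier meets a fork. Partner gives target and passes the chain on through the second chain carrier, which brings in a fresh unit of starting material. Transfer agent gives side product and an idle radical, and the chain stops there. I reckoned 4.1 × 10⁶ M⁻¹ h⁻¹ times 130 mM against 61000 M⁻¹ h⁻¹ times 2.00 M, with partner at saturation and transfer agent at its charge. That gave 4.37 target per side product, which I called the chain yield, the kinetic chain length of this flask. An even fork, a yield of one, is the zero of the scale, and this fork stood above it.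

So each radical should carry the chain yield plus one unit of the charge. The initiator, with a half-life of 1.4 d, supplied radicals amounting to 8.53% of the charge in epsilon and 25.6% in theta. Multiplying gave a cover of 45.8% in epsilon, short of the charge, and 137% in theta, beyond it. In theta I reckoned the fork's share of target at 81.4% of the charge. In epsilon I reckoned the uncarried rest, split with the dormant form at 0.43, at 37.9% as starting material against 37.3% as target, too near for me to call. I chose theta's loading.

The forecast named starting material for epsilon at 44% and target for theta at 59%, with “side product well behind in both runs”. Its figure for starting material in epsilon stood above mine.

The flask gave starting material as leader in epsilon at 43.2%, with target at 28.1%. In theta the leader was target at 60.9%, with starting material at 6.97%. The forecast held on both leaders and both figures.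

The difference in loading may be called the main reason: target in theta stood at 60.9%, and at 28.1% with that difference taken away. Target per side product read 3.13 in theta, below the chain yield of 4.37. For a neighbour of theta charged with 6 mol% I reckoned a supply of 10.2% and a cover of 55.0%, short of the charge. That neighbour ended with starting material at 38.6% ahead of target at 32.6%.

All constants are those of an exercise; the rest is arithmetic.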